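The route rests on cutting the benzylic C9–C11 bond beside ring B. C9 lies between C8 (exocyclic methylene carbon, carried as a ketone) and quaternary C10, and the arene has a phenol ortho to C11. The decalin is therefore built as a C8-oxo C9-ester by a bromonium-initiated bicyclisation of a farnesylacetoacetate whose bromine-bearing centres C3 and C14 both come from one catalytic bis-epoxidation. In the key step the C9 enolate of this β-keto ester adds to an ortho-quinone methide released from 2,4-dibromo-6-(bromomethyl)phenol, forming C9–C11 regiospecifically with the free phenol in place. Decarboxylation then sets C9 anti to the C10 methyl, and methylenation of C8 completes the target.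

Key step: step 10

Remark on numbering: ring A = C1–C5 and C10; ring B = C5–C10. C3 is the ring CHBr, C4 the quaternary carbon with methyl and side chain C12–C15 (C14 = CHBr, C15 = CMe2Cl), C8 the methylene-bearing carbon, C9 the CH that carries benzylic C11.

Assumption: (2E,6E)-farnesyl acetate and the L-fructose-derived enantiomer of the Shi ketone (a catalyst) are taken as purchasable.

Step 1
Reactants: 1 (2E,6E)-farnesyl acetate
Product: 2 (2E,6S,7S,10S)-6,7:10,11-diepoxy-3,7,11-trimethyldodec-2-en-1-yl acetate
Conditions: L-fructose-derived Shi ketone (0.6 equiv), Oxone (2KHSO5·KHSO4·K2SO4), K2CO3, Bu4NHSO4, MeCN–dimethoxymethane / aq. Na2B4O7–Na2EDTA buffer, 0 °C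
Reagents that add atoms: potassium peroxymonosulfate (the oxidant in Oxone), [K+].[O-]S(=O)(=O)OO
Why: Shi asymmetric epoxidation: the chiral dioxirane should deliver oxygen through a spiro transition state to the same face of the two electron-rich trisubstituted alkenes, giving the (S)-configured epoxide carbons that become C3, C4 and C14, while the 2,3-alkene is deactivated by the allylic acetate.

Step 2
Reactants: 2 (2E,6S,7S,10S)-6,7:10,11-diepoxy-3,7,11-trimethyldodec-2-en-1-yl acetate
Product: 3 (2E,6S,7S,10S)-6,7:10,11-diepoxy-3,7,11-trimethyldodec-2-en-1-ol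
Conditions: K2CO3, MeOH, 0 °C → rt
Reagents that add atoms: none
Why: Base-catalysed methanolysis (transesterification) of the acetate; trisubstituted epoxides are inert to carbonate in methanol.

Step 3
Reactants: 3 (2E,6S,7S,10S)-6,7:10,11-diepoxy-3,7,11-trimethyldodec-2-en-1-ol
Product: 5 (2E,6S,7S,10S)-1-bromo-6,7:10,11-diepoxy-3,7,11-trimethyldodec-2-ene, via allylic mesylate 4 (not isolated)
Conditions: MsCl, Et3N, THF, −45 °C; then LiBr, THF, −45 → 0 °C
Reagents that add atoms: lithium bromide, [Li+].[Br-]
Why: Mesylation followed by SN2 displacement with bromide at the primary allylic carbon; the low temperature should prevent epoxide opening and allylic transposition.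

Step 4
Reactants: 5 (2E,6S,7S,10S)-1-bromo-6,7:10,11-diepoxy-3,7,11-trimethyldodec-2-ene; 6 allyl acetoacetate (prop-2-en-1-yl 3-oxobutanoate)
Product: 7 prop-2-en-1-yl (6E,10S,11S,14S)-10,11:14,15-diepoxy-7,11,15-trimethyl-3-oxohexadec-6-enoate
Conditions: NaH, then n-BuLi, THF, 0 °C; then 5, 0 °C; 1 M HCl quench
Reagents that add atoms: none
Why: Acetoacetate dianion γ-alkylation: the more basic terminal carbon of the dianion should displace the allylic bromide (SN2), and the epoxides are inert to the enolate at 0 °C.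

Step 5
Reactants: 7 prop-2-en-1-yl (6E,10S,11S,14S)-10,11:14,15-diepoxy-7,11,15-trimethyl-3-oxohexadec-6-enoate
Product: 8 prop-2-en-1-yl (6E,10R,11S,14R)-10,14-dibromo-11,15-dihydroxy-7,11,15-trimethyl-3-oxohexadec-6-enoate
Conditions: Li2NiBr4, THF, 0 °C → rt; pH 7 phosphate work-up; crude used at once
Reagents that add atoms: dilithium tetrabromonickelate Li2NiBr4, [Li+].[Li+].[Ni+2].[Br-].[Br-].[Br-].[Br-]
Why: Nucleophilic anti opening of both epoxides by soft bromide (SN2) should give the anti-bromohydrins with inversion at C3 and C14; the site of attack does not matter because either regioisomer leads to the same bromonium ion in step 6, and the mild bromide-rich medium should suppress epoxide-to-epoxide cascades.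

Step 6
Reactants: 8 prop-2-en-1-yl (6E,10R,11S,14R)-10,14-dibromo-11,15-dihydroxy-7,11,15-trimethyl-3-oxohexadec-6-enoate
Product: 9 prop-2-en-1-yl (6E,10R,11S,14R)-10,14-dibromo-11,15-dichloro-7,11,15-trimethyl-3-oxohexadec-6-enoate
Conditions: SOCl2 (excess), BnEt3NCl, CH2Cl2, −40 → 0 °C (8 added to the reagent)
Reagents that add atoms: thionyl chloride, ClS(Cl)=O
Why: Chlorodehydroxylation with neighbouring-group participation: each tertiary chlorosulfite should ionise with anchimeric assistance from the vicinal bromine to a bromonium ion that chloride opens at the tertiary carbon, so C3 and C14 keep their configuration and C4 gains chlorine with overall retention; any C3/C4 bromonium ion captured instead by the C5=C10 alkene gives compound 10 and is not lost.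

Step 7
Reactants: 9 prop-2-en-1-yl (6E,10R,11S,14R)-10,14-dibromo-11,15-dichloro-7,11,15-trimethyl-3-oxohexadec-6-enoate
Product: 10 prop-2-en-1-yl (1S,4aS,5R,6R,8aR)-6-bromo-5-[(3R)-3-bromo-4-chloro-4-methylpentyl]-5,8a-dimethyl-2-oxodecahydronaphthalene-1-carboxylate
Conditions: SnCl4 (3 equiv), CH2Cl2, −78 → 0 °C
Reagents that add atoms: none
Why: Bromonium-initiated cation–olefin bicyclisation: SnCl4 should ionise the C4 chloride with bromine participation and π-assistance from the (E)-C5=C10 alkene, and chair–chair anti addition with C-termination by the tin-chelated β-keto ester sets C4, C5 and C10 from C3 (equatorial bromine, trans ring fusion), while the C15 chloride, having no π-nucleophile in reach, can only ionise reversibly.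

Step 8
Reactants: 11 3,5-dibromo-2-hydroxybenzaldehyde
Product: 12 2,4-dibromo-6-(hydroxymethyl)phenol
Conditions: NaBH4, MeOH, 0 °C
Reagents that add atoms: none
Why: Hydride reduction of the aldehyde; the phenol is only deprotonated and returns on acidic work-up.

Step 9
Reactants: 12 2,4-dibromo-6-(hydroxymethyl)phenol
Product: 13 2,4-dibromo-6-(bromomethyl)phenol
Conditions: HBr (33% in AcOH), CH2Cl2, rt
Reagents that add atoms: hydrogen bromide, Br
Why: Acid-mediated substitution of the ortho-hydroxybenzylic alcohol by bromide (SN1 type through the phenol-stabilised benzylic cation).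

Step 10
Reactants: 10 prop-2-en-1-yl (1S,4aS,5R,6R,8aR)-6-bromo-5-[(3R)-3-bromo-4-chloro-4-methylpentyl]-5,8a-dimethyl-2-oxodecahydronaphthalene-1-carboxylate; 13 2,4-dibromo-6-(bromomethyl)phenol
Product: 15 prop-2-en-1-yl (1S,4aS,5R,6R,8aR)-6-bromo-5-[(3R)-3-bromo-4-chloro-4-methylpentyl]-1-[(3,5-dibromo-2-hydroxyphenyl)methyl]-5,8a-dimethyl-2-oxodecahydronaphthalene-1-carboxylate, via ortho-quinone methide 14 (not isolated)
Conditions: Cs2CO3 (2.2 equiv), MeCN, 0 °C → rt, slow addition of 13
Reagents that add atoms: none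
Why: Cs2CO3 deprotonates the phenol of 13, which expels bromide in a 1,4-elimination to the ortho-quinone methide 14, and the caesium enolate of β-keto ester 10 adds through C9 to the exocyclic methylene of 14, driven by rearomatisation. The closest known reaction type is the Michael addition of cyclic β-keto esters and other 1,3-dicarbonyls to ortho-quinone methides generated in situ from ortho-hydroxybenzyl halides. No ring of the target is closed; the adduct may rest as a six-membered hemiketal (phenol oxygen onto C8, 6-exo-trig, reversible), which is only a tautomer of 15. The new quaternary C9 should be attacked on its axial face anti to the axial C10 methyl, but this configuration is of no consequence because C9 is re-protonated in step 11. The selectivities needed are C9 over C7 and carbon over oxygen: the ester makes C9 the only doubly activated carbon, and the soft, unhindered methylene terminus of 14 favours C-alkylation even next to quaternary C10. Carbonate is too weak a base to eliminate the tertiary chloride or the secondary bromides.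

Step 11
Reactants: 15 prop-2-en-1-yl (1S,4aS,5R,6R,8aR)-6-bromo-5-[(3R)-3-bromo-4-chloro-4-methylpentyl]-1-[(3,5-dibromo-2-hydroxyphenyl)methyl]-5,8a-dimethyl-2-oxodecahydronaphthalene-1-carboxylate
Product: 17 (1S,4aS,5R,6R,8aR)-6-bromo-5-[(3R)-3-bromo-4-chloro-4-methylpentyl]-1-[(3,5-dibromo-2-hydroxyphenyl)methyl]-5,8a-dimethyloctahydronaphthalen-2(1H)-one, via β-keto acid 16 (not isolated)
Conditions: Pd(PPh3)4 (5 mol %), morpholine, THF, rt; then AcOH, 45 °C
Reagents that add atoms: none
Why: Palladium-catalysed deallylation (Tsuji–Trost type: zerovalent palladium ionises the allyl ester to a π-allyl complex that morpholine captures, faster at rt than insertion into the aryl bromides) frees β-keto acid 16, which decarboxylates to the C8/C9 enol; protonation of C9 on the axial face anti to the C10 methyl and the thermodynamic preference for the equatorial benzyl group both give H9 trans to the C10 methyl, as in the target.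

Step 12
Reactants: 17 (1S,4aS,5R,6R,8aR)-6-bromo-5-[(3R)-3-bromo-4-chloro-4-methylpentyl]-1-[(3,5-dibromo-2-hydroxyphenyl)methyl]-5,8a-dimethyloctahydronaphthalen-2(1H)-one
Product: 18 2,4-dibromo-6-{[(1R,4aS,5R,6R,8aS)-6-bromo-5-[(3R)-3-bromo-4-chloro-4-methylpentyl]-5,8a-dimethyl-2-methylidenedecahydronaphthalen-1-yl]methyl}phenol
Conditions: Tebbe reagent Cp2Ti(μ-Cl)(μ-CH2)AlMe2 (3 equiv), pyridine, THF–toluene, −40 °C → rt; aq. potassium sodium tartrate work-up
Reagents that add atoms: Tebbe reagent Cp2Ti(μ-Cl)(μ-CH2)AlMe2, C[Al-]1(C)C[Ti]([Cl+]1)(C2C=CC=C2)C3C=CC=C3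
Why: Tebbe methylenation (titanium methylidene [2+2] addition to the C8 ketone, then cycloreversion) is non-basic and non-reducing, so the C9 stereocentre next to the ketone and the vicinal bromochloride should survive; the first equivalent is consumed by the phenol, which is released on work-up.

Compound list
1 | (2E,6E)-farnesyl acetate [(2E,6E)-3,7,11-trimethyldodeca-2,6,10-trien-1-yl acetate] | CC(=O)OC/C=C(\C)CC/C=C(\C)CCC=C(C)C | starting material
2 | (2E,6S,7S,10S)-6,7:10,11-diepoxy-3,7,11-trimethyldodec-2-en-1-yl acetate | CC(=O)OC/C=C(\C)CC[C@@H]1O[C@@]1(C)CC[C@@H]1OC1(C)C | intermediate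
3 | (2E,6S,7S,10S)-6,7:10,11-diepoxy-3,7,11-trimethyldodec-2-en-1-ol | OC/C=C(\C)CC[C@@H]1O[C@@]1(C)CC[C@@H]1OC1(C)C | intermediate
4 | (2E,6S,7S,10S)-6,7:10,11-diepoxy-3,7,11-trimethyldodec-2-en-1-yl methanesulfonate | CS(=O)(=O)OC/C=C(\C)CC[C@@H]1O[C@@]1(C)CC[C@@H]1OC1(C)C | intermediate (not isolated)
5 | (2E,6S,7S,10S)-1-bromo-6,7:10,11-diepoxy-3,7,11-trimethyldodec-2-ene | BrC/C=C(\C)CC[C@@H]1O[C@@]1(C)CC[C@@H]1OC1(C)C | intermediate
6 | allyl acetoacetate (prop-2-en-1-yl 3-oxobutanoate) | C=CCOC(=O)CC(C)=O | starting material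
7 | prop-2-en-1-yl (6E,10S,11S,14S)-10,11:14,15-diepoxy-7,11,15-trimethyl-3-oxohexadec-6-enoate | C=CCOC(=O)CC(=O)CC/C=C(\C)CC[C@@H]1O[C@@]1(C)CC[C@@H]1OC1(C)C | intermediate
8 | prop-2-en-1-yl (6E,10R,11S,14R)-10,14-dibromo-11,15-dihydroxy-7,11,15-trimethyl-3-oxohexadec-6-enoate | C=CCOC(=O)CC(=O)CC/C=C(\C)CC[C@@H](Br)[C@](O)(C)CC[C@@H](Br)C(C)(C)O | intermediate
9 | prop-2-en-1-yl (6E,10R,11S,14R)-10,14-dibromo-11,15-dichloro-7,11,15-trimethyl-3-oxohexadec-6-enoate | C=CCOC(=O)CC(=O)CC/C=C(\C)CC[C@@H](Br)[C@](Cl)(C)CC[C@@H](Br)C(C)(C)Cl | intermediate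
10 | prop-2-en-1-yl (1S,4aS,5R,6R,8aR)-6-bromo-5-[(3R)-3-bromo-4-chloro-4-methylpentyl]-5,8a-dimethyl-2-oxodecahydronaphthalene-1-carboxylate (C9 ester equatorial, in equilibrium with its enol) | O=C1CC[C@@H]2[C@@](C)(CC[C@@H](Br)C(C)(C)Cl)[C@H](Br)CC[C@@]2(C)[C@@H]1C(=O)OCC=C | intermediate
11 | 3,5-dibromo-2-hydroxybenzaldehyde | O=Cc1cc(Br)cc(Br)c1O | starting material
12 | 2,4-dibromo-6-(hydroxymethyl)phenol | OCc1cc(Br)cc(Br)c1O | intermediate
13 | 2,4-dibromo-6-(bromomethyl)phenol | BrCc1cc(Br)cc(Br)c1O | intermediate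
14 | 2,4-dibromo-6-methylidenecyclohexa-2,4-dien-1-one (ortho-quinone methide) | C=C1C=C(Br)C=C(Br)C1=O | intermediate (not isolated)
15 | prop-2-en-1-yl (1S,4aS,5R,6R,8aR)-6-bromo-5-[(3R)-3-bromo-4-chloro-4-methylpentyl]-1-[(3,5-dibromo-2-hydroxyphenyl)methyl]-5,8a-dimethyl-2-oxodecahydronaphthalene-1-carboxylate (benzyl group axial at C9, expected major epimer) | O=C1CC[C@@H]2[C@@](C)(CC[C@@H](Br)C(C)(C)Cl)[C@H](Br)CC[C@@]2(C)[C@]1(Cc3cc(Br)cc(Br)c3O)C(=O)OCC=C | intermediate
16 | (1S,4aS,5R,6R,8aR)-6-bromo-5-[(3R)-3-bromo-4-chloro-4-methylpentyl]-1-[(3,5-dibromo-2-hydroxyphenyl)methyl]-5,8a-dimethyl-2-oxodecahydronaphthalene-1-carboxylic acid | O=C1CC[C@@H]2[C@@](C)(CC[C@@H](Br)C(C)(C)Cl)[C@H](Br)CC[C@@]2(C)[C@]1(Cc3cc(Br)cc(Br)c3O)C(=O)O | intermediate (not isolated)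
17 | (1S,4aS,5R,6R,8aR)-6-bromo-5-[(3R)-3-bromo-4-chloro-4-methylpentyl]-1-[(3,5-dibromo-2-hydroxyphenyl)methyl]-5,8a-dimethyloctahydronaphthalen-2(1H)-one | O=C1CC[C@@H]2[C@@](C)(CC[C@@H](Br)C(C)(C)Cl)[C@H](Br)CC[C@@]2(C)[C@@H]1Cc1cc(Br)cc(Br)c1O | intermediate
18 | 2,4-dibromo-6-{[(1R,4aS,5R,6R,8aS)-6-bromo-5-[(3R)-3-bromo-4-chloro-4-methylpentyl]-5,8a-dimethyl-2-methylidenedecahydronaphthalen-1-yl]methyl}phenol (CNP0318265.2) | C=C1CC[C@@H]2[C@@](C)(CC[C@@H](Br)C(C)(C)Cl)[C@H](Br)CC[C@@]2(C)[C@@H]1Cc1cc(Br)cc(Br)c1O | target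

Total step count: 12. Longest linear sequence: 10 steps (steps 1–7 and 10–12).

Steps most likely to fail

Step 7. Ionisation may not stay confined to C4: the C15 chloride can ionise and eliminate, ionisation at C4 can be too slow, or the keto ester can close through oxygen. The fallback sets out from compound 8 and closes the rings before any tertiary chloride exists. Catalytic TfOH in 1,1,1,3,3,3-hexafluoropropan-2-ol at 0 °C ionises the tertiary alcohols dehydratively. The C4 bromonium ion is consumed by the C5=C10 alkene and the β-keto ester, while the C15 carbinol can only return by rehydration. This should give prop-2-en-1-yl (1S,4aS,5R,6R,8aR)-6-bromo-5-[(3R)-3-bromo-4-hydroxy-4-methylpentyl]-5,8a-dimethyl-2-oxodecahydronaphthalene-1-carboxylate F1. With no π-nucleophile and no second ionisable site left, SOCl2 and BnEt3NCl in CH2Cl2 then convert the single tertiary alcohol into the chloride through its bromonium ion, and the route is rejoined at compound 10.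

Step 10. Carbon–carbon bond formation at the hindered C9 may be slow, so that the quinone methide oligomerises or alkylates the enolate oxygen. The fallback sets out from compound 9 and makes the bond before the rings exist. The same quinone methide (from 13, Cs2CO3, MeCN, 0 °C) is added to the unhindered C9 methylene of the open-chain β-keto ester. This should give prop-2-en-1-yl (6E,10R,11S,14R)-10,14-dibromo-11,15-dichloro-2-[(3,5-dibromo-2-hydroxyphenyl)methyl]-7,11,15-trimethyl-3-oxohexadec-6-enoate F2 as a mixture of epimers at the labile C9. The SnCl4 bicyclisation of step 7 is then run on F2, so that quaternary C9 is created in the ring closure, and the route comes back at compound 15.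

Step 12. The titanium methylidene may be quenched or sequestered by the phenol and by the hemiketal form of 17, and its aluminium partner may ionise the tertiary chloride. The fallback sets out from compound 17 and replaces carbonyl methylenation by a Peterson olefination. Me3SiCH2MgCl with CeCl3 (excess, THF, −78 °C) adds to the C8 ketone from the equatorial direction. This should give the β-hydroxysilane 2,4-dibromo-6-{[6-bromo-5-(3-bromo-4-chloro-4-methylpentyl)-2-hydroxy-5,8a-dimethyl-2-[(trimethylsilyl)methyl]decahydronaphthalen-1-yl]methyl}phenol F3 (C8 hydroxyl axial, cis to the C10 methyl; other centres as in 17). Elimination with aqueous HF in MeCN then gives compound 18 directly.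

Further compounds
F1 | step 7 | prop-2-en-1-yl (1S,4aS,5R,6R,8aR)-6-bromo-5-[(3R)-3-bromo-4-hydroxy-4-methylpentyl]-5,8a-dimethyl-2-oxodecahydronaphthalene-1-carboxylate | O=C1CC[C@@H]2[C@@](C)(CC[C@@H](Br)C(C)(C)O)[C@H](Br)CC[C@@]2(C)[C@@H]1C(=O)OCC=C
F2 | step 10 | prop-2-en-1-yl (6E,10R,11S,14R)-10,14-dibromo-11,15-dichloro-2-[(3,5-dibromo-2-hydroxyphenyl)methyl]-7,11,15-trimethyl-3-oxohexadec-6-enoate (epimers at C2) | C=CCOC(=O)C(Cc1cc(Br)cc(Br)c1O)C(=O)CC/C=C(\C)CC[C@@H](Br)[C@](Cl)(C)CC[C@@H](Br)C(C)(C)Cl
F3 | step 12 | 2,4-dibromo-6-{[6-bromo-5-(3-bromo-4-chloro-4-methylpentyl)-2-hydroxy-5,8a-dimethyl-2-[(trimethylsilyl)methyl]decahydronaphthalen-1-yl]methyl}phenol (C8 hydroxyl axial, other centres as in 17) | O[C@]1(C[Si](C)(C)C)CC[C@@H]2[C@@](C)(CC[C@@H](Br)C(C)(C)Cl)[C@H](Br)CC[C@@]2(C)[C@@H]1Cc1cc(Br)cc(Br)c1O
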